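The data were computed from invented constants, and the scatter is random.

The constants are hidden, so you read one quantity from the autumn readings: Y, G made per E charged 525, the turnover number.

in all of them: L 0.032 M
- autumn: E 0.02 mol%; the very flask that is asked about, followed so far
- winter: E 0.03 mol%; run made earlier
- flask: E 0.02 mol%; time 6.0 h

| run | time / min | G / % |
|---|---|---|
| autumn | 25.0 | 2.8 |
| autumn | 50.0 | 4.0 |
| autumn | 120 | 6.7 |
| autumn | 300 | 10.5 |
| winter | 1.33 | 0.3 |
| winter | 3.00 | 1.2 |
| winter | 6.00 | 0.9 |
| winter | 15.0 | 0.2 |

(standard deviation of a reading: 1 percentage point)
- Thursday's: change nothing and wait 3.0 h more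
- Sunday's: at 6.0 h take out 90% of the G then present, then wait 3.0 h
- Tuesday's: at 6.0 h add E, 50.0% of the amount charged, then wait 3.0 h
- solid, in amounts per volume of the solution: L
- what is taken out of G is counted as made
- candidate steps: Q + E -> G + E; E -> Z; L <-> Q
- at the start none of L is in solution
- additions bring no volume worth counting
- G, in percent of the L first charged, at 6.0 h
- the option that brings most further G ("none" if no option brings more than 2 percentage points) (Thursday's / Sunday's / Tuesday's / none)
- G present, with what was taken out counted in, in percent of the L first charged, after Sunday's
- G present, with what was taken out counted in, in percent of the L first charged, after Tuesday's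

In the autumn flask the slope of G falls by a factor of 2.27 between the early and late readings, so I take E to be dying by E -> Z. I therefore reckon G now a little above the 10.5% read at 300 min, with Thursday's under 2 percentage points. No candidate step consumes G, so Sunday's matches Thursday's. At the start none of L is in solution, so I expect the first E to have worked while Q was still dissolving, and E added at 6.0 h to find Q already in solution. So I use Y as my estimate of a floor for that added E: I reckon Tuesday's gains 5.2 points or more, reaching 15.7% or more.

The forecast gave 11.2%, Tuesday's as best, 12.1% and 16.2%, reasoning “Fresh enzyme at half the charge should add about half the plateau”.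

The flask gives 11.1%, best Tuesday's, 11.1% after Sunday's and 28.5% after Tuesday's.

    Q + E → G + E, rate k1*[Q]^1.5*[E]/(1 + ([Q]/Kh1)^1.5) (30.0 mM, k = 750 /M^1.5/s)
    E → Z (k = 3.50 × 10⁻⁴ /s)
    L ⇌ Q, rate k3*(cs3 - [Q]) while solid is left; crystals form when [Q] > cs3 (solubility = 12.0 mM, k = 2.10 × 10⁻⁴ /s)

Tuesday's brings 17 points, which is 1740 per E added, more than Y of 525. The added E meets Q at 36.6% of the L charged, while the first charge had Q at 11.9% at 36.0 min, with E already down to 47.0%. A neighbouring flask charged with 0.008 mol% of E also starts with no Q: Y predicts 4.20% for it, and it gives 4.97%.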